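Numbering used throughout: 1–7, 11, 13, 14 and 16–22 are isolated compounds or reagents; 8–10, 12 and 15 are intermediates that are not isolated.

## Analysis of the target

Target 22 is a 2,4-dihydroxy-6-alkylbenzoic acid. Ring A (C1–C6) carries a tridecyl chain (C1'–C13') on C1, the carboxyl carbon C7 on C2 and free hydroxyls on C3 and C5; the chain bears acetates at C2' and C12'. The two stereocentres, C2' (R) and C12' (S), are nine methylene groups apart, so neither can steer the other: C12' is best bought and C2' set by a catalyst-controlled step. The sensitive groups are the salicylic-type acid (decarboxylation in hot acid), the electron-rich resorcinol and two secondary acetates, which rule out hydrolytic or strongly basic unmasking at the end. The C2' oxygen is δ to C7, so any intermediate with a free C2' hydroxyl and an acylating C7 group can close to a 3,4-dihydroisocoumarin, which the open acetoxy acid must avoid. The difficulty is therefore the contiguous C1(alkyl)/C2(carboxyl)/C3(oxygen) pattern together with a stereocentre one carbon removed from the benzylic position. The strategy rests on C1 and C2 being adjacent with C2 next to oxygenated C3: this is the pattern left when a carbon nucleophile and carbon dioxide add across a 3,5-dioxygenated benzyne, and the δ-relation lets the C2' oxygen be stored as the ring oxygen of an isocoumarin.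

## Retrosynthetic reasoning

**22 ⇐ 21.** The three O–CH2Ph bonds (two aryl ethers, one ester) are cut last. One hydrogenolysis frees the acid and both phenols under neutral conditions, the only unmasking that the acetates and the acid both tolerate. This is why all three acidic oxygens are carried as benzyl groups.

**21 ⇐ 20 ⇐ 19 ⇐ 18.** Removing the two acetyl groups gives diol ester 20, and cutting the C2'–H bond gives ketone 19. The ketone is flanked by two methylene groups, a case where small-molecule catalysts discriminate poorly, so an enzyme is chosen. The forward reduction must give the (R)-alcohol, and acetylation must then outrun attack of the new hydroxyl on the hindered C7 ester. The silyl group is removed before the reduction (19 ⇐ 18) so that no desilylating or basic reagent meets the δ-hydroxy ester.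

**18 ⇐ 17 ⇐ 16.** The benzyl ester goes back to acid 17, and the C2' ketone plus C7 acid go back to the enol lactone of isocoumarin 16 by re-forming the C7–O bond. The 1,5-relation between C7 and the C2' oxygen becomes one ring; the forward direction needs only saponification and O-alkylation of the carboxylate.

**16 ⇐ 13 + 5 + 14.** Three bonds are cut at once: C1–C1', C2–C7 and O–C2'. Cutting here, and not at C1'–C2', keeps the arene partner derived from a symmetric phenol and the chain partner a plain terminal alkyne. Forward, benzyne 15 released from 13 must take the alkynyl carbon at C1 and carbon dioxide 14 at C2, and the carboxylate must close on the alkyne in the 6-endo sense.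

**13 ⇐ 11 ⇐ 7 ⇐ 6.** The O–S and C–Si bonds of 13 lead back to silyl carbamate 11 and then to carbamate 7 of phenol 6. The carbamate directs metalation to the position that becomes C2; because both positions ortho to the phenol oxygen of 6 are equivalent, only one silylation product is possible there.

**5 ⇐ 4 ⇐ 3 ⇐ 1 + 2.** The Si–O bond is cut, the triple bond is moved back from the chain terminus to C3–C4, and the sp–sp3 bond C4–C5 of 3 is cut to give 1 and 2. The C12' stereocentre is bought with 1 and never touched again.

## Alternatives that were turned down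

**Alternative 1:** Ring A is taken apart completely: its carbons come from the linear diketo-dioxinone A2, and ring bond C1–C2 forms last. In the forward step A2 is heated so that the dioxinone fragments, the resulting acyl group is trapped as a benzyl ester, and base then acid drive aldol closure between C2 and the C1 ketone with dehydration to resorcylate A1.
- For: the phenols arrive free, the acid arrives as its benzyl ester, and both stereocentres come in with the chain. C2' is set early on a small molecule, and on that point this alternative is stronger than the chosen route.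
- Against: in the open chain the C1 carbonyl has the C2' silyloxy group in the β-position, so E1cB elimination competes with aldol closure. A2 needs an enantioenriched β-silyloxy acyl donor and two dioxinone acylations, so the sequence before ring formation is roughly twice as long. A1 still needs silyl-to-acetyl exchange beside free phenols and passes through the same δ-hydroxy ester.
- In its place the chosen route buys the ring and joins ring, chain and carboxyl in one catalytic step, at the price of a late reduction.

**Alternative 2:** The cut is at C3–C4 and C5–C6. Heating cyclobutenone A4 with silyloxyalkyne A5 starts an electrocyclic cascade (ring opening, (2+2) addition, ring opening, 6-pi closure, tautomerisation) that gives resorcinol monosilyl ether A3.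
- For: neutral conditions, unambiguous placement of the chain meta to both oxygens, and stereocentres set beforehand.
- Against: A3 has no C7. The carboxyl must be added afterwards at C2 in competition with C4 between the two oxygens, by forcing carboxylation or by formylation and oxidation. The differentiated phenols are of no use for a symmetric resorcinol. A4 needs its own multistep synthesis, and the route builds a benzene ring that can be bought.
- It is longer and leaves the most congested substituent unsolved, which the chosen key step installs together with the chain.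

**Alternative 3:** The cut is at C6–C1 and C4–C5. Pyrone A7 and ketene acetal A8 combine in an inverse-demand Diels–Alder addition, followed by decarboxylative aromatisation with loss of one benzyloxy group, to give A6.
- For: A6 is the complete benzylated skeleton with both stereocentres (it equals 21 with silyl in place of acetyl). In how much of the target the key step delivers, this alternative is as strong as or stronger than the chosen one, and it needs no late ketone reduction.
- Against: A7 is a densely substituted heterocycle whose preparation (acylation with the chiral chain acid, pyrone closure, selective O-benzylation) is longer than the whole aryne branch. The C2' silyloxy group is β to the electrophilic pyrone C6, so elimination threatens. The 4-alkoxy donor lowers the reactivity of the diene and calls for heat, and A8 is hydrolytically fragile.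
- The chosen route offers simple partners (a symmetric phenol, a terminal alkyne) and fewer steps.

Key step: step 7

Assumption: the ketoreductase of step 11 is taken from a commercial screening panel and selected for the (2'R)-alcohol; metal alkoxides, acetylides, phenoxides and carboxylates that exist only until work-up are treated as forms of the numbered compounds.

## Route

Step 1
Reactants: 1 (S)-but-3-yn-2-ol; 2 1-bromononane
Product: 3 (2S)-tridec-3-yn-2-ol
Conditions: n-BuLi (2.1 equiv), THF, −78 °C; then 2, DMPU, −78 °C → rt; H2O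
Reagents that add atoms: none
Why: The alkoxide–acetylide dianion of 1 is alkylated at carbon by the primary bromide (SN2 acetylide alkylation); the lithium alkoxide is a poor nucleophile and the carbinol stereocentre is not involved.

Step 2
Reactants: 3 (2S)-tridec-3-yn-2-ol
Product: 4 (2S)-tridec-12-yn-2-ol
Conditions: KH, H2N(CH2)3NH2, 0 °C → rt; H2O
Reagents that add atoms: none
Why: Alkyne zipper reaction: potassium 3-aminopropylamide moves the triple bond along the chain by allene–alkyne prototropy until the terminal acetylide traps it; the adjacent alkoxide disfavours deprotonation at the carbinol carbon, so secondary propargylic alkoxides are expected to keep their configuration.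

Step 3
Reactants: 4 (2S)-tridec-12-yn-2-ol
Product: 5 tert-butyl(dimethyl){[(2S)-tridec-12-yn-2-yl]oxy}silane
Conditions: TBSCl, imidazole, DMF, rt
Reagents that add atoms: tert-butyldimethylsilyl chloride, CC(C)(C)[Si](C)(C)Cl
Why: Standard imidazole-promoted O-silylation of a secondary alcohol; the free hydroxyl must be masked because alcohols add to arynes.

Step 4
Reactants: 6 3,5-bis(benzyloxy)phenol
Product: 7 3,5-bis(benzyloxy)phenyl propan-2-ylcarbamate
Conditions: i-PrNCO, Et3N (cat.), CH2Cl2, rt
Reagents that add atoms: isopropyl isocyanate, CC(C)N=C=O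
Why: Amine-catalysed addition of the phenol to the isocyanate (carbamoylation) installs a directing group that can later be removed under mild base.

Step 5
Reactants: 7 3,5-bis(benzyloxy)phenyl propan-2-ylcarbamate
Product: 11 3,5-bis(benzyloxy)-2-(trimethylsilyl)phenyl propan-2-ylcarbamate, via N-silyl carbamate 8 (not isolated), via ortho-lithiated N-silyl carbamate 9 (not isolated), via N,C-bis-silyl carbamate 10 (not isolated)
Conditions: TBSOTf, TMEDA, Et2O, 0 °C → rt; n-BuLi, TMEDA, −78 °C; TMSCl, −78 °C → rt; cold aq. NaHSO4
Reagents that add atoms: chlorotrimethylsilane, C[Si](C)(C)Cl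
Why: Directed ortho-metalation: transient N-silylation makes the carbamate a tertiary directing group, and lithiation goes to the position flanked by the carbamate (the stronger director) and a benzyloxy group, not to C4 between the two ethers; the two such positions are equivalent, TMSCl traps the aryllithium at −78 °C before any carbamoyl migration, and the N–Si bond is hydrolysed on work-up.

Step 6
Reactants: 11 3,5-bis(benzyloxy)-2-(trimethylsilyl)phenyl propan-2-ylcarbamate
Product: 13 3,5-bis(benzyloxy)-2-(trimethylsilyl)phenyl trifluoromethanesulfonate, via 3,5-bis(benzyloxy)-2-(trimethylsilyl)phenol 12 (not isolated)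
Conditions: DBU, Et2NH, MeCN, 40 °C; then PhNTf2, rt
Reagents that add atoms: N-phenylbis(trifluoromethanesulfonimide), O=S(=O)(N(c1ccccc1)S(=O)(=O)C(F)(F)F)C(F)(F)F
Why: DBU deprotonates the N–H carbamate, which expels the isocyanate (E1cB, scavenged by Et2NH as a urea); the phenoxide of 12 is triflated in the same flask, so the acid-sensitive, electron-rich silylphenol is never isolated.

Step 7
Reactants: 13 3,5-bis(benzyloxy)-2-(trimethylsilyl)phenyl trifluoromethanesulfonate; 5 tert-butyl(dimethyl){[(2S)-tridec-12-yn-2-yl]oxy}silane; 14 carbon dioxide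
Product: 16 6,8-bis(benzyloxy)-3-[(10S)-10-{[tert-butyl(dimethyl)silyl]oxy}undecyl]-1H-isochromen-1-one, via 3,5-bis(benzyloxy)benzyne 15 (not isolated)
Conditions: (IPr)CuCl [IPr = 1,3-bis(2,6-diisopropylphenyl)imidazol-2-ylidene] (10 mol%), CsF, Cs2CO3, CO2 (1 atm), MeCN, 80–100 °C
Reagents that add atoms: none
Why: CsF removes the trimethylsilyl group of 13 and the ortho triflate leaves, releasing benzyne 15 in low concentration. (IPr)CuCl, carbonate and alkyne 5 give an alkynylcopper carbene complex of monovalent copper, which adds across the strained triple bond of 15 to give an ortho-alkynyl arylcopper. The benzyloxy group on C3 of 15 withdraws inductively and distorts the aryne so that C1 is the more electrophilic carbon; the alkynyl carbon therefore bonds to C1 (C1–C1') and copper sits on C2 beside the oxygen. The arylcopper inserts carbon dioxide 14, forming C2–C7 as a copper carboxylate. The carboxylate oxygen then attacks the copper-activated alkyne at the distal, alkyl-bearing carbon in a 6-endo-dig closure that forms O–C2' and the pyranone ring, and protonolysis of the vinylcopper by a further molecule of 5 returns the catalyst. The closest known reaction type is the carbene–copper catalysed three-component coupling of arynes, terminal alkynes and carbon dioxide to 3-substituted isocoumarins. No stereocentre is formed and the remote C12' silyl ether is a spectator. The step needs regioselective aryne addition (secured by the C3 benzyloxy group; the C5 group is meta to both aryne carbons), carboxylation before protonation of the arylcopper (dry medium, carbon dioxide atmosphere) and 6-endo over 5-exo closure (favoured by the bulky carbene–copper carboxylate and the alkyl substituent on C2').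

Step 8
Reactants: 16 6,8-bis(benzyloxy)-3-[(10S)-10-{[tert-butyl(dimethyl)silyl]oxy}undecyl]-1H-isochromen-1-one
Product: 17 2,4-bis(benzyloxy)-6-[(12S)-12-{[tert-butyl(dimethyl)silyl]oxy}-2-oxotridecyl]benzoic acid
Conditions: KOH, THF/H2O, 60 °C; then cold 1 M HCl to pH 4
Reagents that add atoms: potassium hydroxide, [K+].[OH-]
Why: Saponification of the enol lactone by acyl–oxygen cleavage releases the enol, which tautomerises to the C2' ketone; the secondary silyl ether and benzyl ethers are stable to aqueous hydroxide, and an alcohol-free medium avoids ring opening to an alkyl ester.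

Step 9
Reactants: 17 2,4-bis(benzyloxy)-6-[(12S)-12-{[tert-butyl(dimethyl)silyl]oxy}-2-oxotridecyl]benzoic acid
Product: 18 benzyl 2,4-bis(benzyloxy)-6-[(12S)-12-{[tert-butyl(dimethyl)silyl]oxy}-2-oxotridecyl]benzoate
Conditions: BnBr, KHCO3, DMF, rt
Reagents that add atoms: benzyl bromide, BrCc1ccccc1
Why: SN2 O-alkylation of the carboxylate esterifies the hindered acid without attack at its carbonyl; bicarbonate is too weak to enolise the benzylic ketone appreciably, so C-benzylation and Claisen-type closure onto the ester are avoided.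

Step 10
Reactants: 18 benzyl 2,4-bis(benzyloxy)-6-[(12S)-12-{[tert-butyl(dimethyl)silyl]oxy}-2-oxotridecyl]benzoate
Product: 19 benzyl 2,4-bis(benzyloxy)-6-[(12S)-12-hydroxy-2-oxotridecyl]benzoate
Conditions: HF·pyridine, pyridine/THF, 0 °C → rt
Reagents that add atoms: none
Why: Buffered fluoride cleaves the Si–O bond and leaves ketone, benzyl ester and benzyl ethers alone; doing this before the reduction keeps fluoride away from the later δ-hydroxy ester.

Step 11
Reactants: 19 benzyl 2,4-bis(benzyloxy)-6-[(12S)-12-hydroxy-2-oxotridecyl]benzoate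
Product: 20 benzyl 2,4-bis(benzyloxy)-6-[(2R,12S)-2,12-dihydroxytridecyl]benzoate
Conditions: ketoreductase ((R)-selective, from panel), NADP+ (cat.), i-PrOH (15% v/v), DMSO (10%), phosphate buffer pH 7.0, 30 °C
Reagents that add atoms: none
Why: Enzymatic asymmetric reduction of a 1-aryl-2-alkanone: NADPH delivers hydride to the Si face of the C2' carbonyl within a pocket that tells the arylmethyl flank from the linear alkyl flank, so C2' (R) is set by the enzyme alone, independent of the remote C12' centre; neutral pH, 30 °C and the large excess of i-PrOH over substrate protect the hindered 2,6-disubstituted benzyl ester from lactonisation and the C12' carbinol from redox scrambling.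

Step 12
Reactants: 20 benzyl 2,4-bis(benzyloxy)-6-[(2R,12S)-2,12-dihydroxytridecyl]benzoate
Product: 21 benzyl 2,4-bis(benzyloxy)-6-[(2R,12S)-2,12-bis(acetyloxy)tridecyl]benzoate
Conditions: Ac2O, pyridine, DMAP (cat.), CH2Cl2, 0 °C → rt
Reagents that add atoms: acetic anhydride, CC(=O)OC(C)=O
Why: DMAP-catalysed acylation of both secondary alcohols; no alkoxide is formed in pyridine, so acetylation should be much faster than closure of the C2' hydroxyl onto the twisted, hindered C7 ester.

Step 13
Reactants: 21 benzyl 2,4-bis(benzyloxy)-6-[(2R,12S)-2,12-bis(acetyloxy)tridecyl]benzoate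
Product: 22 2-[(2R,12S)-2,12-bis(acetyloxy)tridecyl]-4,6-dihydroxybenzoic acid
Conditions: H2 (1 atm), 10% Pd/C, EtOAc, rt
Reagents that add atoms: none
Why: Hydrogenolysis cleaves the two aryl benzyl ethers and the benzyl ester under neutral conditions; the non-benzylic secondary acetates, the arene and both stereocentres are untouched.

## Compound list

1 | (S)-but-3-yn-2-ol | C[C@H](O)C#C | starting material
2 | 1-bromononane | CCCCCCCCCBr | starting material
3 | (2S)-tridec-3-yn-2-ol | C[C@H](O)C#CCCCCCCCCC | intermediate
4 | (2S)-tridec-12-yn-2-ol | C[C@H](O)CCCCCCCCCC#C | intermediate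
5 | tert-butyl(dimethyl){[(2S)-tridec-12-yn-2-yl]oxy}silane | C#CCCCCCCCCC[C@H](C)O[Si](C)(C)C(C)(C)C | intermediate
6 | 3,5-bis(benzyloxy)phenol | Oc1cc(OCc2ccccc2)cc(OCc2ccccc2)c1 | starting material
7 | 3,5-bis(benzyloxy)phenyl propan-2-ylcarbamate | CC(C)NC(=O)Oc1cc(OCc2ccccc2)cc(OCc2ccccc2)c1 | intermediate
8 | 3,5-bis(benzyloxy)phenyl [tert-butyl(dimethyl)silyl](propan-2-yl)carbamate | CC(C)N(C(=O)Oc1cc(OCc2ccccc2)cc(OCc2ccccc2)c1)[Si](C)(C)C(C)(C)C | intermediate
9 | [2,4-bis(benzyloxy)-6-({[tert-butyl(dimethyl)silyl](propan-2-yl)carbamoyl}oxy)phenyl]lithium | [Li]c1c(OC(=O)N(C(C)C)[Si](C)(C)C(C)(C)C)cc(OCc2ccccc2)cc1OCc1ccccc1 | intermediate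
10 | 3,5-bis(benzyloxy)-2-(trimethylsilyl)phenyl [tert-butyl(dimethyl)silyl](propan-2-yl)carbamate | CC(C)N(C(=O)Oc1cc(OCc2ccccc2)cc(OCc2ccccc2)c1[Si](C)(C)C)[Si](C)(C)C(C)(C)C | intermediate
11 | 3,5-bis(benzyloxy)-2-(trimethylsilyl)phenyl propan-2-ylcarbamate | CC(C)NC(=O)Oc1cc(OCc2ccccc2)cc(OCc2ccccc2)c1[Si](C)(C)C | intermediate
12 | 3,5-bis(benzyloxy)-2-(trimethylsilyl)phenol | C[Si](C)(C)c1c(O)cc(OCc2ccccc2)cc1OCc1ccccc1 | intermediate
13 | 3,5-bis(benzyloxy)-2-(trimethylsilyl)phenyl trifluoromethanesulfonate | C[Si](C)(C)c1c(OS(=O)(=O)C(F)(F)F)cc(OCc2ccccc2)cc1OCc1ccccc1 | intermediate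
14 | carbon dioxide | O=C=O | starting material
15 | 3,5-bis(benzyloxy)benzyne | C1#CC(OCc2ccccc2)=CC(OCc2ccccc2)=C1 | intermediate
16 | 6,8-bis(benzyloxy)-3-[(10S)-10-{[tert-butyl(dimethyl)silyl]oxy}undecyl]-1H-isochromen-1-one | O=C1OC(CCCCCCCCC[C@H](C)O[Si](C)(C)C(C)(C)C)=Cc2cc(OCc3ccccc3)cc(OCc3ccccc3)c12 | intermediate
17 | 2,4-bis(benzyloxy)-6-[(12S)-12-{[tert-butyl(dimethyl)silyl]oxy}-2-oxotridecyl]benzoic acid | O=C(O)c1c(OCc2ccccc2)cc(OCc2ccccc2)cc1CC(=O)CCCCCCCCC[C@H](C)O[Si](C)(C)C(C)(C)C | intermediate
18 | benzyl 2,4-bis(benzyloxy)-6-[(12S)-12-{[tert-butyl(dimethyl)silyl]oxy}-2-oxotridecyl]benzoate | O=C(OCc1ccccc1)c1c(OCc2ccccc2)cc(OCc2ccccc2)cc1CC(=O)CCCCCCCCC[C@H](C)O[Si](C)(C)C(C)(C)C | intermediate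
19 | benzyl 2,4-bis(benzyloxy)-6-[(12S)-12-hydroxy-2-oxotridecyl]benzoate | O=C(OCc1ccccc1)c1c(OCc2ccccc2)cc(OCc2ccccc2)cc1CC(=O)CCCCCCCCC[C@H](C)O | intermediate
20 | benzyl 2,4-bis(benzyloxy)-6-[(2R,12S)-2,12-dihydroxytridecyl]benzoate | O=C(OCc1ccccc1)c1c(OCc2ccccc2)cc(OCc2ccccc2)cc1C[C@H](O)CCCCCCCCC[C@H](C)O | intermediate
21 | benzyl 2,4-bis(benzyloxy)-6-[(2R,12S)-2,12-bis(acetyloxy)tridecyl]benzoate | O=C(OCc1ccccc1)c1c(OCc2ccccc2)cc(OCc2ccccc2)cc1C[C@H](OC(C)=O)CCCCCCCCC[C@H](C)OC(C)=O | intermediate
22 | 2-[(2R,12S)-2,12-bis(acetyloxy)tridecyl]-4,6-dihydroxybenzoic acid | CC(=O)O[C@H](CCCCCCCCC[C@H](C)OC(C)=O)Cc1cc(O)cc(O)c1C(=O)O | target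

## Step count and least certain steps

Total step count: 13. Longest linear sequence: 10 steps (steps 1–3, then 7–13; the aryne branch, steps 4–6, then 7–13, is equally long).

**Step 7 (key step).** The most likely failures are protonation of the ortho-alkynyl arylcopper before it captures carbon dioxide, closure in the 5-exo sense, erosion of regiocontrol in the aryne addition, and fluoride-induced loss of the C12' silyl ether at the reaction temperature followed by O-arylation. The fallback fixes the substitution pattern by cross-coupling instead of aryne addition. It sets out from alkyne 5. The aryl partner is made from methyl 2,4,6-trihydroxybenzoate F1 by twofold O-benzylation (BnBr, K2CO3, acetone; the chelated hydroxyl stays free) to methyl 2,4-bis(benzyloxy)-6-hydroxybenzoate F2 and triflation (Tf2O, pyridine) to methyl 2,4-bis(benzyloxy)-6-{[(trifluoromethyl)sulfonyl]oxy}benzoate F3. Sonogashira coupling of F3 with 5 (PdCl2(PPh3)2, CuI, Et3N, DMF, 60 °C) should give methyl 2,4-bis(benzyloxy)-6-[(12S)-12-{[tert-butyl(dimethyl)silyl]oxy}tridec-1-yn-1-yl]benzoate F4. Gold-catalysed 6-endo-dig attack of the ester carbonyl on the alkyne with loss of the methyl group (Ph3PAuCl/AgOTf, wet MeCN) returns to the route at 16.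

**Step 11.** The most likely failure is poor binding and turnover of a very lipophilic ketone with two large flanks, with weak facial discrimination; slow lactonisation of the δ-hydroxy ester during a long incubation is a second concern. The fallback sets the centre by alkene hydrogenation and sets out from 16. Enantioselective hydrogenation of the C3=C4 bond uses the chiral ruthenium carbene–diamine catalyst formed in situ from Ru(cod)(2-methylallyl)2, a chiral 1,3-bis[1-(naphthalen-1-yl)ethyl]imidazolinium tetrafluoroborate, KOt-Bu and a chiral 1,2-diphenylethane-1,2-diamine, under H2 pressure with the ligand enantiomers chosen for the 3R product. This should give (3R)-6,8-bis(benzyloxy)-3-[(10S)-10-{[tert-butyl(dimethyl)silyl]oxy}undecyl]-3,4-dihydro-1H-isochromen-1-one F5. HF·pyridine gives (3R)-6,8-bis(benzyloxy)-3-[(10S)-10-hydroxyundecyl]-3,4-dihydro-1H-isochromen-1-one F6. KOH in THF/H2O opens the lactone to potassium 2,4-bis(benzyloxy)-6-[(2R,12S)-2,12-dihydroxytridecyl]benzoate F7; excess base is neutralised with CO2 and the dried salt is O-benzylated (BnBr, DMF), coming back at 20.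

**Step 12.** The risk is that closure of the C2' hydroxyl onto the C7 ester (lactonisation with loss of the benzyl group) competes with O-acetylation, here or while 20 is handled. The fallback removes the acylating group at C7 while C2' is acetylated and sets out from 20.
- Lactonisation is driven to completion (camphorsulfonic acid cat., toluene) to give the dihydroisocoumarin F6 named above.
- LiAlH4 reduces it to (2R,12S)-1-[3,5-bis(benzyloxy)-2-(hydroxymethyl)phenyl]tridecane-2,12-diol F8.
- TBSCl/imidazole silylates the primary benzylic hydroxyl, giving (2R,12S)-1-[3,5-bis(benzyloxy)-2-({[tert-butyl(dimethyl)silyl]oxy}methyl)phenyl]tridecane-2,12-diol F9.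
- Ac2O/pyridine/DMAP gives (2R,12S)-1-[3,5-bis(benzyloxy)-2-({[tert-butyl(dimethyl)silyl]oxy}methyl)phenyl]tridecane-2,12-diyl diacetate F10.
- HF·pyridine gives (2R,12S)-1-[3,5-bis(benzyloxy)-2-(hydroxymethyl)phenyl]tridecane-2,12-diyl diacetate F11.
- Dess–Martin periodinane gives (2R,12S)-1-[3,5-bis(benzyloxy)-2-formylphenyl]tridecane-2,12-diyl diacetate F12.
- Pinnick oxidation (NaClO2, NaH2PO4, 2-methylbut-2-ene) gives 2,4-bis(benzyloxy)-6-[(2R,12S)-2,12-bis(acetyloxy)tridecyl]benzoic acid F13.
- Hydrogenolysis (H2, Pd/C) comes back at 22.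

**Step 2.** The risks are incomplete migration of the triple bond over nine positions and partial erosion of the carbinol configuration under the strongly basic conditions. The fallback builds the terminal alkyne by displacement and sets out from 1. Silylation (TBSCl, imidazole) gives tert-butyl{[(2S)-but-3-yn-2-yl]oxy}dimethylsilane F14. Lithiation and alkylation at the bromide end of 1-bromo-7-chloroheptane (n-BuLi, THF/DMPU) gives tert-butyl{[(2S)-11-chloroundec-3-yn-2-yl]oxy}dimethylsilane F15. Hydrogenation (H2, Pt/C, EtOAc) gives tert-butyl{[(2S)-11-chloroundecan-2-yl]oxy}dimethylsilane F16. Displacement of chloride with lithium acetylide–ethylenediamine in DMSO comes back at 5.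

**Step 5.** The risks are metalation at C4 between the two ethers, deprotonation of a benzylic OCH2 group followed by [1,2]-Wittig rearrangement, and protodesilylation of the electron-rich arylsilane on acidic work-up. The fallback places silicon by halogen–metal exchange and sets out from 6. Amine-catalysed ortho-bromination (NBS, i-Pr2NH cat., CH2Cl2, −78 °C) gives 3,5-bis(benzyloxy)-2-bromophenol F17. O-Silylation (hexamethyldisilazane, THF, reflux) gives [3,5-bis(benzyloxy)-2-bromophenoxy](trimethyl)silane F18. Bromine–lithium exchange (n-BuLi, THF, −100 °C) triggers oxygen-to-carbon silyl migration to the lithium phenoxide of 12, which is trapped with Tf2O and comes back at 13.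

## Further compounds

F1 | step 7 | methyl 2,4,6-trihydroxybenzoate | COC(=O)c1c(O)cc(O)cc1O
F2 | step 7 | methyl 2,4-bis(benzyloxy)-6-hydroxybenzoate | COC(=O)c1c(O)cc(OCc2ccccc2)cc1OCc1ccccc1
F3 | step 7 | methyl 2,4-bis(benzyloxy)-6-{[(trifluoromethyl)sulfonyl]oxy}benzoate | COC(=O)c1c(OS(=O)(=O)C(F)(F)F)cc(OCc2ccccc2)cc1OCc1ccccc1
F4 | step 7 | methyl 2,4-bis(benzyloxy)-6-[(12S)-12-{[tert-butyl(dimethyl)silyl]oxy}tridec-1-yn-1-yl]benzoate | COC(=O)c1c(OCc2ccccc2)cc(OCc2ccccc2)cc1C#CCCCCCCCCC[C@H](C)O[Si](C)(C)C(C)(C)C
F5 | step 11 | (3R)-6,8-bis(benzyloxy)-3-[(10S)-10-{[tert-butyl(dimethyl)silyl]oxy}undecyl]-3,4-dihydro-1H-isochromen-1-one | O=C1O[C@H](CCCCCCCCC[C@H](C)O[Si](C)(C)C(C)(C)C)Cc2cc(OCc3ccccc3)cc(OCc3ccccc3)c12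
F6 | step 11 | (3R)-6,8-bis(benzyloxy)-3-[(10S)-10-hydroxyundecyl]-3,4-dihydro-1H-isochromen-1-one | O=C1O[C@H](CCCCCCCCC[C@H](C)O)Cc2cc(OCc3ccccc3)cc(OCc3ccccc3)c12
F7 | step 11 | potassium 2,4-bis(benzyloxy)-6-[(2R,12S)-2,12-dihydroxytridecyl]benzoate | [K+].[O-]C(=O)c1c(OCc2ccccc2)cc(OCc2ccccc2)cc1C[C@H](O)CCCCCCCCC[C@H](C)O
F8 | step 12 | (2R,12S)-1-[3,5-bis(benzyloxy)-2-(hydroxymethyl)phenyl]tridecane-2,12-diol | OCc1c(OCc2ccccc2)cc(OCc2ccccc2)cc1C[C@H](O)CCCCCCCCC[C@H](C)O
F9 | step 12 | (2R,12S)-1-[3,5-bis(benzyloxy)-2-({[tert-butyl(dimethyl)silyl]oxy}methyl)phenyl]tridecane-2,12-diol | CC(C)(C)[Si](C)(C)OCc1c(OCc2ccccc2)cc(OCc2ccccc2)cc1C[C@H](O)CCCCCCCCC[C@H](C)O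
F10 | step 12 | (2R,12S)-1-[3,5-bis(benzyloxy)-2-({[tert-butyl(dimethyl)silyl]oxy}methyl)phenyl]tridecane-2,12-diyl diacetate | CC(C)(C)[Si](C)(C)OCc1c(OCc2ccccc2)cc(OCc2ccccc2)cc1C[C@H](OC(C)=O)CCCCCCCCC[C@H](C)OC(C)=O
F11 | step 12 | (2R,12S)-1-[3,5-bis(benzyloxy)-2-(hydroxymethyl)phenyl]tridecane-2,12-diyl diacetate | OCc1c(OCc2ccccc2)cc(OCc2ccccc2)cc1C[C@H](OC(C)=O)CCCCCCCCC[C@H](C)OC(C)=O
F12 | step 12 | (2R,12S)-1-[3,5-bis(benzyloxy)-2-formylphenyl]tridecane-2,12-diyl diacetate | O=Cc1c(OCc2ccccc2)cc(OCc2ccccc2)cc1C[C@H](OC(C)=O)CCCCCCCCC[C@H](C)OC(C)=O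
F13 | step 12 | 2,4-bis(benzyloxy)-6-[(2R,12S)-2,12-bis(acetyloxy)tridecyl]benzoic acid | O=C(O)c1c(OCc2ccccc2)cc(OCc2ccccc2)cc1C[C@H](OC(C)=O)CCCCCCCCC[C@H](C)OC(C)=O
F14 | step 2 | tert-butyl{[(2S)-but-3-yn-2-yl]oxy}dimethylsilane | C[C@H](O[Si](C)(C)C(C)(C)C)C#C
F15 | step 2 | tert-butyl{[(2S)-11-chloroundec-3-yn-2-yl]oxy}dimethylsilane | C[C@H](O[Si](C)(C)C(C)(C)C)C#CCCCCCCCCl
F16 | step 2 | tert-butyl{[(2S)-11-chloroundecan-2-yl]oxy}dimethylsilane | C[C@H](O[Si](C)(C)C(C)(C)C)CCCCCCCCCCl
F17 | step 5 | 3,5-bis(benzyloxy)-2-bromophenol | Oc1cc(OCc2ccccc2)cc(OCc2ccccc2)c1Br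
F18 | step 5 | [3,5-bis(benzyloxy)-2-bromophenoxy](trimethyl)silane | C[Si](C)(C)Oc1cc(OCc2ccccc2)cc(OCc2ccccc2)c1Br
A1 | alternative 1 | benzyl 2-[(2R,12S)-2,12-bis(tert-butyldimethylsilyloxy)tridecyl]-4,6-dihydroxybenzoate | CC(C)(C)[Si](C)(C)O[C@H](CCCCCCCCC[C@H](C)O[Si](C)(C)C(C)(C)C)Cc1cc(O)cc(O)c1C(=O)OCc1ccccc1
A2 | alternative 1 | 6-[(6R,16S)-6,16-bis(tert-butyldimethylsilyloxy)-2,4-dioxoheptadecyl]-2,2-dimethyl-4H-1,3-dioxin-4-one | CC1(C)OC(=O)C=C(CC(=O)CC(=O)C[C@H](O[Si](C)(C)C(C)(C)C)CCCCCCCCC[C@H](C)O[Si](C)(C)C(C)(C)C)O1
A3 | alternative 2 | 3-[(2R,12S)-2,12-bis(tert-butyldimethylsilyloxy)tridecyl]-5-(triisopropylsilyloxy)phenol | CC(C)(C)[Si](C)(C)O[C@H](CCCCCCCCC[C@H](C)O[Si](C)(C)C(C)(C)C)Cc1cc(O)cc(O[Si](C(C)C)(C(C)C)C(C)C)c1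
A4 | alternative 2 | 3-[(2R,12S)-2,12-bis(tert-butyldimethylsilyloxy)tridecyl]cyclobut-2-en-1-one | O=C1C=C(C[C@H](O[Si](C)(C)C(C)(C)C)CCCCCCCCC[C@H](C)O[Si](C)(C)C(C)(C)C)C1
A5 | alternative 2 | (triisopropylsilyloxy)ethyne | C#CO[Si](C(C)C)(C(C)C)C(C)C
A6 | alternative 3 | benzyl 2,4-bis(benzyloxy)-6-[(2R,12S)-2,12-bis(tert-butyldimethylsilyloxy)tridecyl]benzoate | CC(C)(C)[Si](C)(C)O[C@H](CCCCCCCCC[C@H](C)O[Si](C)(C)C(C)(C)C)Cc1cc(OCc2ccccc2)cc(OCc2ccccc2)c1C(=O)OCc1ccccc1
A7 | alternative 3 | benzyl 4-(benzyloxy)-6-[(2R,12S)-2,12-bis(tert-butyldimethylsilyloxy)tridecyl]-2-oxo-2H-pyran-5-carboxylate | O=C1C=C(OCc2ccccc2)C(C(=O)OCc2ccccc2)=C(C[C@H](O[Si](C)(C)C(C)(C)C)CCCCCCCCC[C@H](C)O[Si](C)(C)C(C)(C)C)O1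
A8 | alternative 3 | 1,1-bis(benzyloxy)ethene | C=C(OCc1ccccc1)OCc1ccccc1
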